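**Retrosynthetic overview**
1. 8,8a-Deoxyoleandolide ⇐ acetonide hydrolysis ⇐ 14-membered lactone closed last by a C1–O13 bond (acyl transfer from the auxiliary-bearing imide to the C13 hydroxyl).
2. Seco-imide ⇐ C10–C11 syn-aldol between a C1–C10 ethyl ketone and a C11–C14 aldehyde (sets C10, C11; C12, C13 come with the aldehyde).
3. C1–C10 ketone ⇐ C4–C5 syn,syn β-ketoimide aldol, then C3 syn-reduction (sets C4, C5, C3; C2 from the β-ketoimide).
4. C5–C10 keto-aldehyde ⇐ desymmetrising ethylation of meso-2,4-dimethylglutaric anhydride (sets C6, C8).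
5. Ring order: temporary 1,3-dioxane (C3/C5 acetonide) first, 14-membered lactone last.

Assumption: anhydride 1 is bought (it is also made in one step from commercial 2,4-dimethylglutaric acid), and the enantiomer written for the borane in step 12 is taken to be the one that gives the drawn configuration (otherwise its antipode is used).

Atom numbers C1–C14 below are macrolide numbers.

**Step 1**
Reactants: 1 (3R,5S)-3,5-dimethyloxane-2,6-dione (meso-2,4-dimethylglutaric anhydride)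
Product: 2 (2S,4R)-2,4-dimethyl-5-oxoheptanoic acid
Conditions: Et2Zn, [Rh(cod)Cl]2 (2.5 mol %), t-Bu-PHOX (5.5 mol %, the appropriate enantiomer for the drawn configuration), THF, 50 °C; then 1 M HCl
Reagents that add atoms: diethylzinc CC[Zn]CC
Why: Rhodium/phosphinooxazoline-catalysed enantioselective desymmetrising alkylation of a meso-anhydride (Rovis-type acyl cross-coupling), in which insertion into one enantiotopic acyl–O bond, transmetalation and reductive elimination give the keto acid, so C6 and C8 come from the meso substrate and their absolute sense from the ligand.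

**Step 2**
Reactants: 2 (2S,4R)-2,4-dimethyl-5-oxoheptanoic acid
Product: 3 S-ethyl (2S,4R)-2,4-dimethyl-5-oxoheptanethioate
Conditions: EtSH, DCC, DMAP (cat.), CH2Cl2, 0 °C to rt
Reagents that add atoms: ethanethiol CCS
Why: Steglich thioesterification under mild carbodiimide activation leaves the ketone and the α-stereocentre untouched.

**Step 3**
Reactants: 3 S-ethyl (2S,4R)-2,4-dimethyl-5-oxoheptanethioate
Product: 4 (2S,4R)-2,4-dimethyl-5-oxoheptanal
Conditions: Et3SiH, 10% Pd/C, acetone, rt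
Reagents that add atoms: none
Why: Fukuyama reduction is selective for the thioester over the ketone and stops at the aldehyde without epimerising C6.

**Step 4**
Reactants: 5 (S)-4-benzyl-3-propanoyl-1,3-oxazolidin-2-one
Product: 7 (S)-4-benzyl-3-[(R)-2-methyl-3-oxopentanoyl]-1,3-oxazolidin-2-one, via lithium Z-enolate 6 (not isolated)
Conditions: LiN(i-Pr)2, THF, −78 °C; then EtCOCl, −78 °C; AcOH quench
Reagents that add atoms: propanoyl chloride CCC(=O)Cl
Why: Evans asymmetric acylation, in which the chelated lithium Z-enolate is acylated on the face opposite the benzyl group to set C2 (R), and the β-ketoimide does not epimerise because allylic strain keeps its C2–H out of conjugation.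

**Step 5**
Reactants: 7 (S)-4-benzyl-3-[(R)-2-methyl-3-oxopentanoyl]-1,3-oxazolidin-2-one; 4 (2S,4R)-2,4-dimethyl-5-oxoheptanal
Product: 9 (S)-4-benzyl-3-[(2R,4R,5S,6S,8R)-5-hydroxy-2,4,6,8-tetramethyl-3,9-dioxoundecanoyl]-1,3-oxazolidin-2-one, via trichlorotitanium Z-enolate 8 (not isolated)
Conditions: TiCl4, i-Pr2NEt, CH2Cl2, −10 °C; then 4, −78 to −40 °C; aq NH4Cl
Reagents that add atoms: none
Why: Evans titanium-mediated syn,syn β-ketoimide aldol, in which the chelated Z-enolate adds through a chair transition state under control of the C2 methyl centre to set C4 and C5 (2,4-syn, 4,5-syn), anti-Felkin addition to the α-methyl aldehyde (normal for Z-enolates) being the matched case and the C9 ketone of 4 staying untouched.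

**Step 6**
Reactants: 9 (S)-4-benzyl-3-[(2R,4R,5S,6S,8R)-5-hydroxy-2,4,6,8-tetramethyl-3,9-dioxoundecanoyl]-1,3-oxazolidin-2-one
Product: 10 (S)-4-benzyl-3-[(2R,3S,4R,5S,6S,8R)-3,5-dihydroxy-2,4,6,8-tetramethyl-9-oxoundecanoyl]-1,3-oxazolidin-2-one
Conditions: catecholborane, THF, −10 °C; then aq potassium sodium tartrate
Reagents that add atoms: none
Why: Hydroxyl-directed syn-reduction (Evans catecholborane protocol), in which the C5 hydroxyl forms an aryloxyborane that chelates and activates only the C3 ketone, external hydride adds axially to the half-chair chelate to set C3 syn to C5, and the isolated C9 ketone (no β-hydroxyl) reacts far more slowly.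

**Step 7**
Reactants: 10 (S)-4-benzyl-3-[(2R,3S,4R,5S,6S,8R)-3,5-dihydroxy-2,4,6,8-tetramethyl-9-oxoundecanoyl]-1,3-oxazolidin-2-one
Product: 11 (S)-4-benzyl-3-[(2R,3S,4R,5S,6S,8R)-3,5-(isopropylidenedioxy)-2,4,6,8-tetramethyl-9-oxoundecanoyl]-1,3-oxazolidin-2-one
Conditions: 2-methoxypropene, PPTS (cat.), CH2Cl2, 0 °C
Reagents that add atoms: 2-methoxypropene COC(C)=C
Why: Kinetic acetonide formation on the syn-1,3-diol (3,5-diequatorial chair), which also stops C5–OH from lactonising onto C1 or forming a hemiketal with C9.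

**Step 8**
Reactants: 5 (S)-4-benzyl-3-propanoyl-1,3-oxazolidin-2-one
Product: 13 (S)-4-benzyl-3-[(2S,3R)-3-hydroxy-2-methylbutanoyl]-1,3-oxazolidin-2-one, via dibutylboron Z-enolate 12 (not isolated)
Conditions: n-Bu2BOTf, Et3N, CH2Cl2, 0 °C; then MeCHO, −78 to 0 °C; then H2O2, MeOH, pH 7 buffer (NaH2PO4/Na2HPO4)
Reagents that add atoms: acetaldehyde CC=O
Why: Evans boron syn-aldol through the Z-enolate and a Zimmerman–Traxler chair, the auxiliary setting the future C12 and C13 as (2S,3R).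

**Step 9**
Reactants: 13 (S)-4-benzyl-3-[(2S,3R)-3-hydroxy-2-methylbutanoyl]-1,3-oxazolidin-2-one
Product: 14 (2S,3R)-3-hydroxy-N-methoxy-N,2-dimethylbutanamide
Conditions: MeNHOMe·HCl, AlMe3, CH2Cl2, −20 to 0 °C; aq potassium sodium tartrate
Reagents that add atoms: N,O-dimethylhydroxylamine hydrochloride CNOC.Cl
Why: Weinreb transamidation by the aluminium amide, assisted by the free β-hydroxyl, releases the auxiliary without touching either stereocentre.

**Step 10**
Reactants: 14 (2S,3R)-3-hydroxy-N-methoxy-N,2-dimethylbutanamide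
Product: 15 (2S,3R)-N-methoxy-N,2-dimethyl-3-(triethylsilyloxy)butanamide
Conditions: Et3SiCl, imidazole, DMF, 0 °C to rt
Reagents that add atoms: chlorotriethylsilane CC[Si](CC)(CC)Cl
Why: Standard silylation of a secondary alcohol, TES being chosen so it can later be removed next to an acetonide.

**Step 11**
Reactants: 15 (2S,3R)-N-methoxy-N,2-dimethyl-3-(triethylsilyloxy)butanamide
Product: 16 (2S,3R)-2-methyl-3-(triethylsilyloxy)butanal
Conditions: i-Bu2AlH, THF, −78 °C; aq potassium sodium tartrate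
Reagents that add atoms: none
Why: Weinreb amide reduction stops at the chelated hemiaminal and gives the aldehyde without epimerisation.

**Step 12**
Reactants: 11 (S)-4-benzyl-3-[(2R,3S,4R,5S,6S,8R)-3,5-(isopropylidenedioxy)-2,4,6,8-tetramethyl-9-oxoundecanoyl]-1,3-oxazolidin-2-one; 16 (2S,3R)-2-methyl-3-(triethylsilyloxy)butanal
Product: 18 (S)-4-benzyl-3-[(2R,3S,4R,5S,6S,8R,10R,11S,12R,13R)-11-hydroxy-3,5-(isopropylidenedioxy)-2,4,6,8,10,12-hexamethyl-9-oxo-13-(triethylsilyloxy)tetradecanoyl]-1,3-oxazolidin-2-one, via diisopinocampheylboron Z-enolate 17 (not isolated)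
Conditions: (+)-Ipc2BOTf, i-Pr2NEt, CH2Cl2, −78 °C; then 16, −78 to −20 °C; then H2O2, MeOH, pH 7 buffer (NaH2PO4/Na2HPO4), 0 °C
Reagents that add atoms: none
Why: Paterson-type reagent-controlled boron syn-aldol, in which only the ethyl ketone is enolised (the α-branched imide is not) to the Z-enolate, whose chair transition state sets C10 (R) and C11 (S) under isopinocampheyl control, reinforced by anti-Felkin addition to 16 and overriding the weak opposite bias of C8.

**Step 13**
Reactants: 18 the C13 triethylsilyl ether aldol adduct named in step 12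
Product: 19 (S)-4-benzyl-3-[(2R,3S,4R,5S,6S,8R,10R,11S,12S,13R)-11,13-dihydroxy-3,5-(isopropylidenedioxy)-2,4,6,8,10,12-hexamethyl-9-oxotetradecanoyl]-1,3-oxazolidin-2-one
Conditions: HF·pyridine, pyridine, THF, 0 °C
Reagents that add atoms: none
Why: Buffered fluoride cleaves the secondary TES ether while acetonide, imide and β-hydroxy ketone survive (the C12 descriptor changes by CIP priority only).

**Step 14**
Reactants: 19 the 11,13-diol seco-imide named in step 13
Product: 20 3,5-O-isopropylidene-8,8a-deoxyoleandolide (14-membered lactone, 2R,3S,4R,5S,6S,8R,10R,11S,12R,13R)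
Conditions: Zn4(OCOCF3)6O (10 mol %), DMAP (20 mol %), toluene, 60 °C, slow addition of 19 (final 1 mM)
Reagents that add atoms: none
Why: Proposed new method: direct macrolactonization by acyl transfer from the Evans N-acyl oxazolidinone to the C13 hydroxyl inside a μ-oxo zinc cluster, where the two imide carbonyls chelate one zinc centre (as in the known Lewis-acid-catalysed alcoholysis of N-acyl oxazolidinones) and C13–OH sits as an alkoxide on a neighbouring zinc centre (as in the cluster's known transesterification of methyl esters), so the C1–O13 bond forms within the cluster and the oxazolidinone is expelled; C13–OH should win over C11–OH (flanked by two methyl-bearing carbons, hydrogen-bonded to the C9 ketone, leading to a more strained 12-membered ring), the reversible 9,13-hemiketal can only react through its open form, and the acetonide supplies the turn; the closest known reactions are these intermolecular imide alcoholyses and thioester or mixed-anhydride macrolactonizations, none of which has been run as a ring closure from the auxiliary-bearing imide.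

**Step 15**
Reactants: 20 3,5-O-isopropylidene-8,8a-deoxyoleandolide
Product: 21 8,8a-deoxyoleandolide, (3R,4S,5R,6S,7S,9R,11R,12S,13R,14R)-4,6,12-trihydroxy-3,5,7,9,11,13,14-heptamethyl-1-oxacyclotetradecane-2,10-dione
Conditions: 1 M HCl, THF, rt
Reagents that add atoms: none
Why: Mild acid hydrolysis of the acetonide, tolerated by the lactone and the β-hydroxy ketone (the product may equilibrate with its 5,9-hemiketal in solution).

**Compound list**
1 | (3R,5S)-3,5-dimethyloxane-2,6-dione (meso-2,4-dimethylglutaric anhydride) | O=C1[C@@H](C)C[C@@H](C)C(=O)O1 | starting material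
2 | (2S,4R)-2,4-dimethyl-5-oxoheptanoic acid | OC(=O)[C@@H](C)C[C@@H](C)C(=O)CC | intermediate
3 | S-ethyl (2S,4R)-2,4-dimethyl-5-oxoheptanethioate | CCSC(=O)[C@@H](C)C[C@@H](C)C(=O)CC | intermediate
4 | (2S,4R)-2,4-dimethyl-5-oxoheptanal | O=C[C@@H](C)C[C@@H](C)C(=O)CC | intermediate
5 | (S)-4-benzyl-3-propanoyl-1,3-oxazolidin-2-one | CCC(=O)N1[C@@H](Cc2ccccc2)COC1=O | starting material
6 | lithium (Z)-enolate of 5 | C/C=C(\O[Li])N1[C@@H](Cc2ccccc2)COC1=O | intermediate
7 | (S)-4-benzyl-3-[(R)-2-methyl-3-oxopentanoyl]-1,3-oxazolidin-2-one | O=C([C@H](C)C(=O)CC)N1[C@@H](Cc2ccccc2)COC1=O | intermediate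
8 | trichlorotitanium (Z)-enolate of 7 (C3–C4 enolate) | C/C=C(\O[Ti](Cl)(Cl)Cl)[C@@H](C)C(=O)N1[C@@H](Cc2ccccc2)COC1=O | intermediate
9 | (S)-4-benzyl-3-[(2R,4R,5S,6S,8R)-5-hydroxy-2,4,6,8-tetramethyl-3,9-dioxoundecanoyl]-1,3-oxazolidin-2-one | O=C([C@H](C)C(=O)[C@H](C)[C@@H](O)[C@@H](C)C[C@@H](C)C(=O)CC)N1[C@@H](Cc2ccccc2)COC1=O | intermediate
10 | (S)-4-benzyl-3-[(2R,3S,4R,5S,6S,8R)-3,5-dihydroxy-2,4,6,8-tetramethyl-9-oxoundecanoyl]-1,3-oxazolidin-2-one | O=C([C@H](C)[C@@H](O)[C@H](C)[C@@H](O)[C@@H](C)C[C@@H](C)C(=O)CC)N1[C@@H](Cc2ccccc2)COC1=O | intermediate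
11 | (S)-4-benzyl-3-[(2R,3S,4R,5S,6S,8R)-3,5-(isopropylidenedioxy)-2,4,6,8-tetramethyl-9-oxoundecanoyl]-1,3-oxazolidin-2-one | O=C([C@H](C)[C@H]2OC(C)(C)O[C@H]([C@H]2C)[C@@H](C)C[C@@H](C)C(=O)CC)N1[C@@H](Cc3ccccc3)COC1=O | intermediate
12 | dibutylboron (Z)-enolate of 5 | C/C=C(\OB(CCCC)CCCC)N1[C@@H](Cc2ccccc2)COC1=O | intermediate
13 | (S)-4-benzyl-3-[(2S,3R)-3-hydroxy-2-methylbutanoyl]-1,3-oxazolidin-2-one | O=C([C@@H](C)[C@@H](C)O)N1[C@@H](Cc2ccccc2)COC1=O | intermediate
14 | (2S,3R)-3-hydroxy-N-methoxy-N,2-dimethylbutanamide | CON(C)C(=O)[C@@H](C)[C@@H](C)O | intermediate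
15 | (2S,3R)-N-methoxy-N,2-dimethyl-3-(triethylsilyloxy)butanamide | CON(C)C(=O)[C@@H](C)[C@@H](C)O[Si](CC)(CC)CC | intermediate
16 | (2S,3R)-2-methyl-3-(triethylsilyloxy)butanal | O=C[C@@H](C)[C@@H](C)O[Si](CC)(CC)CC | intermediate
17 | diisopinocampheylboron (Z)-enolate of 11 (C9–C10 enolate; isopinocampheyl groups 1S,2R,3S,5S) | O=C([C@H](C)[C@H]2OC(C)(C)O[C@H]([C@H]2C)[C@@H](C)C[C@@H](C)/C(OB([C@H]3C[C@H]4C[C@@H]([C@@H]3C)C4(C)C)[C@H]3C[C@H]4C[C@@H]([C@@H]3C)C4(C)C)=C/C)N1[C@@H](Cc5ccccc5)COC1=O | intermediate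
18 | (S)-4-benzyl-3-[(2R,3S,4R,5S,6S,8R,10R,11S,12R,13R)-11-hydroxy-3,5-(isopropylidenedioxy)-2,4,6,8,10,12-hexamethyl-9-oxo-13-(triethylsilyloxy)tetradecanoyl]-1,3-oxazolidin-2-one | O=C([C@H](C)[C@H]2OC(C)(C)O[C@H]([C@H]2C)[C@@H](C)C[C@@H](C)C(=O)[C@H](C)[C@@H](O)[C@@H](C)[C@@H](C)O[Si](CC)(CC)CC)N1[C@@H](Cc3ccccc3)COC1=O | intermediate
19 | (S)-4-benzyl-3-[(2R,3S,4R,5S,6S,8R,10R,11S,12S,13R)-11,13-dihydroxy-3,5-(isopropylidenedioxy)-2,4,6,8,10,12-hexamethyl-9-oxotetradecanoyl]-1,3-oxazolidin-2-one | O=C([C@H](C)[C@H]2OC(C)(C)O[C@H]([C@H]2C)[C@@H](C)C[C@@H](C)C(=O)[C@H](C)[C@@H](O)[C@@H](C)[C@@H](C)O)N1[C@@H](Cc3ccccc3)COC1=O | intermediate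
20 | 3,5-O-isopropylidene-8,8a-deoxyoleandolide (2R,3S,4R,5S,6S,8R,10R,11S,12R,13R) | O=C1[C@H](C)[C@H]2OC(C)(C)O[C@H]([C@H]2C)[C@@H](C)C[C@@H](C)C(=O)[C@H](C)[C@@H](O)[C@@H](C)[C@@H](C)O1 | intermediate
21 | 8,8a-deoxyoleandolide | C[C@@H]1[C@@H](O)[C@@H](C)C[C@@H](C)C(=O)[C@H](C)[C@@H](O)[C@@H](C)[C@@H](C)OC(=O)[C@H](C)[C@H]1O | target

**Step count and risks**
Total step count: 15. Longest linear sequence: 10 (steps 1, 2, 3, 5, 6, 7, 12, 13, 14, 15, from anhydride 1).

Steps most likely to fail: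

Step 14 (the proposed imide-to-lactone acyl transfer). The ring closure may be too slow at high dilution, the 9,13-hemiketal may hold back the C13 hydroxyl, or the C11 hydroxyl may give the 12-membered lactone. Fallback with known chemistry, setting out from 19: LiOH/H2O2 in THF–H2O at 0 °C removes the auxiliary to give the seco acid F1. 2,4,6-Trichlorobenzoyl chloride and Et3N in THF convert it into the mixed anhydride F2. Slow addition of F2 to DMAP in toluene at high dilution closes the ring (Yamaguchi macrolactonization) and comes back to the route at 20.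

Step 12 (late double-stereodifferentiating aldol on a large ketone). Reagent control may not override the C8 bias, or enolisation may be slow next to the imide. Fallback by changing the order of assembly, setting out from thioester 3: (+)-Ipc2BOTf/i-Pr2NEt gives the boron enolate F3, which adds to 16 to give the hydroxy ketone thioester F4, so the diastereomers can be separated on a small compound. Et3SiOTf/2,6-lutidine gives the bis-silyl ether F5. Et3SiH with Pd/C gives the aldehyde F6. Titanium enolate 8 (from 7) adds to F6 to give the aldol adduct F7. Catecholborane gives the syn-diol F8, and 2-methoxypropene/PPTS gives the acetonide F9. HF·pyridine then removes both triethylsilyl groups and comes back to the route at 19.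

Step 6 (chemoselective reduction of the C3 ketone beside the C9 ketone). Some C9 reduction is possible. Fallback that accepts over-reduction, setting out from 9: excess Zn(BH4)2 in Et2O/CH2Cl2 (−78 to −20 °C) reduces both ketones, C3 syn to C5 through the zinc chelate and C9 unselectively, to the triol F10. 2,2-Dimethoxypropane/PPTS engages only the syn-3,5-diol to give the acetonide alcohol F11. Dess–Martin periodinane with NaHCO3 in CH2Cl2 re-oxidises the lone C9 carbinol and comes back to the route at 11.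

**Further compounds**
F1 | step 14 | seco acid (2R,3S,4R,5S,6S,8R,10R,11S,12S,13R)-11,13-dihydroxy-3,5-(isopropylidenedioxy)-2,4,6,8,10,12-hexamethyl-9-oxotetradecanoic acid | OC(=O)[C@H](C)[C@H]1OC(C)(C)O[C@H]([C@H]1C)[C@@H](C)C[C@@H](C)C(=O)[C@H](C)[C@@H](O)[C@@H](C)[C@@H](C)O
F2 | step 14 | mixed anhydride of F1 with 2,4,6-trichlorobenzoic acid | O=C(OC(=O)[C@H](C)[C@H]1OC(C)(C)O[C@H]([C@H]1C)[C@@H](C)C[C@@H](C)C(=O)[C@H](C)[C@@H](O)[C@@H](C)[C@@H](C)O)c1c(Cl)cc(Cl)cc1Cl
F3 | step 12 | boron enolate: diisopinocampheylboron (Z)-enolate of 3 | CCSC(=O)[C@@H](C)C[C@@H](C)/C(OB([C@H]1C[C@H]2C[C@@H]([C@@H]1C)C2(C)C)[C@H]1C[C@H]2C[C@@H]([C@@H]1C)C2(C)C)=C/C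
F4 | step 12 | hydroxy ketone thioester S-ethyl (2S,4R,6R,7S,8R,9R)-7-hydroxy-2,4,6,8-tetramethyl-5-oxo-9-(triethylsilyloxy)decanethioate | CCSC(=O)[C@@H](C)C[C@@H](C)C(=O)[C@H](C)[C@@H](O)[C@@H](C)[C@@H](C)O[Si](CC)(CC)CC
F5 | step 12 | bis-silyl ether S-ethyl (2S,4R,6R,7S,8S,9R)-2,4,6,8-tetramethyl-5-oxo-7,9-bis(triethylsilyloxy)decanethioate | CCSC(=O)[C@@H](C)C[C@@H](C)C(=O)[C@H](C)[C@@H](O[Si](CC)(CC)CC)[C@@H](C)[C@@H](C)O[Si](CC)(CC)CC
F6 | step 12 | aldehyde (2S,4R,6R,7S,8S,9R)-2,4,6,8-tetramethyl-5-oxo-7,9-bis(triethylsilyloxy)decanal | O=C[C@@H](C)C[C@@H](C)C(=O)[C@H](C)[C@@H](O[Si](CC)(CC)CC)[C@@H](C)[C@@H](C)O[Si](CC)(CC)CC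
F7 | step 12 | aldol adduct (S)-4-benzyl-3-[(2R,4R,5S,6S,8R,10R,11S,12S,13R)-5-hydroxy-2,4,6,8,10,12-hexamethyl-3,9-dioxo-11,13-bis(triethylsilyloxy)tetradecanoyl]-1,3-oxazolidin-2-one | O=C([C@H](C)C(=O)[C@H](C)[C@@H](O)[C@@H](C)C[C@@H](C)C(=O)[C@H](C)[C@@H](O[Si](CC)(CC)CC)[C@@H](C)[C@@H](C)O[Si](CC)(CC)CC)N1[C@@H](Cc2ccccc2)COC1=O
F8 | step 12 | syn-diol (S)-4-benzyl-3-[(2R,3S,4R,5S,6S,8R,10R,11S,12S,13R)-3,5-dihydroxy-2,4,6,8,10,12-hexamethyl-9-oxo-11,13-bis(triethylsilyloxy)tetradecanoyl]-1,3-oxazolidin-2-one | O=C([C@H](C)[C@@H](O)[C@H](C)[C@@H](O)[C@@H](C)C[C@@H](C)C(=O)[C@H](C)[C@@H](O[Si](CC)(CC)CC)[C@@H](C)[C@@H](C)O[Si](CC)(CC)CC)N1[C@@H](Cc2ccccc2)COC1=O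
F9 | step 12 | acetonide: 3,5-O-isopropylidene derivative of F8 | O=C([C@H](C)[C@H]2OC(C)(C)O[C@H]([C@H]2C)[C@@H](C)C[C@@H](C)C(=O)[C@H](C)[C@@H](O[Si](CC)(CC)CC)[C@@H](C)[C@@H](C)O[Si](CC)(CC)CC)N1[C@@H](Cc3ccccc3)COC1=O
F10 | step 6 | triol (S)-4-benzyl-3-[(2R,3S,4R,5S,6S,8R,9RS)-3,5,9-trihydroxy-2,4,6,8-tetramethylundecanoyl]-1,3-oxazolidin-2-one (C9 epimers) | O=C([C@H](C)[C@@H](O)[C@H](C)[C@@H](O)[C@@H](C)C[C@@H](C)C(O)CC)N1[C@@H](Cc2ccccc2)COC1=O
F11 | step 6 | acetonide alcohol: 3,5-O-isopropylidene derivative of F10 (C9 epimers) | O=C([C@H](C)[C@H]2OC(C)(C)O[C@H]([C@H]2C)[C@@H](C)C[C@@H](C)C(O)CC)N1[C@@H](Cc3ccccc3)COC1=O
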